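**Retrosynthetic overview**

1. Flemistrictin D is a 2,2-dimethyl-2H-chromene (O1, C2, C3=C4, C4a, C8a) fused to a fully substituted hydroquinone (5-OH, 6-acyl, 7-OMe, 8-OH). The pyran ring is cut last: 15 ⇐ spiro[2,5-dihydrofuran–cyclohexa-2,4-dienone] 13, in which C4 sits on C8a and moves to C4a (1,2-vinyl shift with rearomatisation, five- to six-membered ring enlargement).
2. 13 ⇐ phenol 12 by oxidative dearomatisation: the C8 phenol carries a (Z)-CH=CH–CMe2OH chain on C8a, and its tertiary hydroxyl closes the spiro ether.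
3. 12 ⇐ aryl bromide 5: Sonogashira coupling with 2-methylbut-3-yn-2-ol and Lindlar reduction (brings C2, C3, C4 and O1); ortho-lithiation between OMe and OMOM with Weinreb acylation (the dihydrochalcone ketone on C6).
4. 5 ⇐ 5-bromovanillin (silyl ether, Baeyer–Villiger, MOM ether). Ring order: the benzene ring is bought, the five-membered spiro 2,5-dihydrofuran is made in step 8 and enlarged to the 2H-pyran in step 9.
5. Enabling feature: in 13 the spiro carbon (future C8a) bears both O1 and C4 and lies between the dienone carbonyl (C8) and the only hydrogen-bearing ring carbon (C4a). Carbonyl protonation puts positive charge on C4a, and the shift of C4 leaves a cation on C8a that O1 stabilises.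

Key step: step 9

Remark on the chemistry: the target has no stereocentre and its ring alkene is necessarily cis, so it is achiral and no enantiocontrol is needed. The only stereocentre on the route (the spiro carbon of 13) is formed racemic and is erased in step 9.

**Route**

Step 1
Reactants: 1 5-bromovanillin (3-bromo-4-hydroxy-5-methoxybenzaldehyde)
Product: 2 3-bromo-5-methoxy-4-(triisopropylsilyloxy)benzaldehyde
Conditions: TIPSCl, imidazole, DMF, rt
Reagents that add atoms: triisopropylsilyl chloride, CC(C)[Si](Cl)(C(C)C)C(C)C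
Why: O-silylation of the acidic phenol (imidazole-promoted) masks the future C8 hydroxyl with a group that should survive peracid, organolithium and hydrogenation and is removed orthogonally by fluoride.

Step 2
Reactants: 2 3-bromo-5-methoxy-4-(triisopropylsilyloxy)benzaldehyde
Product: 4 3-bromo-5-methoxy-4-(triisopropylsilyloxy)phenol, via aryl formate 3 (not isolated)
Conditions: mCPBA, CH2Cl2, 0 °C → rt; then Et3N (cat.), MeOH, rt
Reagents that add atoms: meta-chloroperbenzoic acid, OOC(=O)c1cccc(Cl)c1
Why: Baeyer–Villiger oxidation of an electron-rich benzaldehyde, in which the aryl group with its para silyloxy donor migrates in the Criegee adduct; mild methanolysis of the formate should free the phenol without touching the aryl silyl ether.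

Step 3
Reactants: 4 3-bromo-5-methoxy-4-(triisopropylsilyloxy)phenol
Product: 5 1-bromo-3-methoxy-5-(methoxymethoxy)-2-(triisopropylsilyloxy)benzene
Conditions: MOMCl, i-Pr2NEt, CH2Cl2, 0 °C → rt
Reagents that add atoms: chloromethyl methyl ether, COCCl
Why: O-alkylation of the unhindered phenol installs the MOM acetal, which later directs the ortho-lithiation and is lost under the acid of the last step.

Step 4
Reactants: 5 1-bromo-3-methoxy-5-(methoxymethoxy)-2-(triisopropylsilyloxy)benzene; 6 2-methylbut-3-yn-2-ol
Product: 7 4-[3-methoxy-5-(methoxymethoxy)-2-(triisopropylsilyloxy)phenyl]-2-methylbut-3-yn-2-ol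
Conditions: Pd(PhCN)2Cl2 (cat.), P(t-Bu)3·HBF4 (cat.), CuI (cat.), i-Pr2NH, dioxane, rt → 50 °C
Reagents that add atoms: none
Why: Sonogashira coupling with a bulky electron-rich phosphine should engage the electron-rich aryl bromide, and the ortho silyl ether prevents the cycloisomerisation to a benzofuran that a free ortho phenol would undergo.

Step 5
Reactants: 7 4-[3-methoxy-5-(methoxymethoxy)-2-(triisopropylsilyloxy)phenyl]-2-methylbut-3-yn-2-ol; 8 N-methoxy-N-methyl-3-phenylpropanamide
Product: 10 1-[4-(3-hydroxy-3-methylbut-1-yn-1-yl)-2-methoxy-6-(methoxymethoxy)-3-(triisopropylsilyloxy)phenyl]-3-phenylpropan-1-one, via dilithiated arene 9 (not isolated)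
Conditions: n-BuLi (2.2 equiv), THF, −78 → 0 °C; then 8, −78 °C → rt; AcOH quench
Reagents that add atoms: none
Why: Directed ortho-metalation: after the tertiary alcohol is deprotonated, the second equivalent of base should remove the ring proton flanked by OMe and OMOM (cooperative direction), and Weinreb-amide acylation stops at the ketone because the chelated tetrahedral adduct collapses only on work-up.

Step 6
Reactants: 10 1-[4-(3-hydroxy-3-methylbut-1-yn-1-yl)-2-methoxy-6-(methoxymethoxy)-3-(triisopropylsilyloxy)phenyl]-3-phenylpropan-1-one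
Product: 11 1-{4-[(1Z)-3-hydroxy-3-methylbut-1-en-1-yl]-2-methoxy-6-(methoxymethoxy)-3-(triisopropylsilyloxy)phenyl}-3-phenylpropan-1-one
Conditions: H2 (1 atm), Lindlar catalyst, quinoline, EtOAc, rt
Reagents that add atoms: none
Why: Lindlar semi-hydrogenation delivers hydrogen syn and so sets the Z geometry that the tertiary hydroxyl needs to reach the ring carbon; the aryl ketone, silyl ether and acetal should be inert.

Step 7
Reactants: 11 1-{4-[(1Z)-3-hydroxy-3-methylbut-1-en-1-yl]-2-methoxy-6-(methoxymethoxy)-3-(triisopropylsilyloxy)phenyl}-3-phenylpropan-1-one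
Product: 12 1-{3-hydroxy-4-[(1Z)-3-hydroxy-3-methylbut-1-en-1-yl]-2-methoxy-6-(methoxymethoxy)phenyl}-3-phenylpropan-1-one
Conditions: TBAF (1.1 equiv), AcOH (1.1 equiv), THF, 0 °C
Reagents that add atoms: none
Why: Fluoride-mediated cleavage of the aryl silyl ether under acetic acid buffering should release the phenol without acid strong enough to ionise the Z-allylic tertiary alcohol, which would close an isomeric pyran onto this phenol oxygen; 12 is used at once.

Step 8
Reactants: 12 1-{3-hydroxy-4-[(1Z)-3-hydroxy-3-methylbut-1-en-1-yl]-2-methoxy-6-(methoxymethoxy)phenyl}-3-phenylpropan-1-one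
Product: 13 (±)-7-methoxy-9-(methoxymethoxy)-2,2-dimethyl-8-(3-phenylpropanoyl)-1-oxaspiro[4.5]deca-3,7,9-trien-6-one
Conditions: PhI(OAc)2 (1.1 equiv), NaHCO3, MeCN, 0 °C
Reagents that add atoms: none
Why: Hypervalent-iodine oxidative dearomatisation (ortho-spiroetherification): ligand exchange gives the aryloxy-λ3-iodane and the tethered tertiary hydroxyl attacks the ortho carbon that carries the alkenyl chain (5-exo-trig) with loss of PhI, an intramolecular capture that should outrun attack of acetate at the oxygenated ortho and para carbons in the buffered, non-nucleophilic medium; the spiro stereocentre forms racemic and is erased in step 9.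

Step 9
Reactants: 13 (±)-7-methoxy-9-(methoxymethoxy)-2,2-dimethyl-8-(3-phenylpropanoyl)-1-oxaspiro[4.5]deca-3,7,9-trien-6-one
Product: 15 Flemistrictin D, via MOM-protected chromene 14 (not isolated)
Conditions: (+)-CSA (20 mol %), CH2Cl2, 0 °C → rt; then MeOH, 40 °C
Reagents that add atoms: none
Why: Protonation of the dienone carbonyl turns 13 into the ipso σ-complex of an aryl ether; the vinyl carbon of the dihydrofuran then migrates from the spiro carbon to the adjacent ring CH (1,2-shift) to give an arenium ion with the charge on the oxygen-bearing carbon, which loses the proton of that CH and aromatises, after which methanol and the same acid exchange off the MOM acetal. The closest known reaction type is the dienone–phenol rearrangement of spirocyclohexadienones (spiro ether to chroman), a semipinacol-type shift. No ring is closed by cyclisation: the six-membered 2H-pyran arises from the five-membered 2,5-dihydrofuran because the shift inserts the aromatic carbon C4a into the ring. No stereocentre is formed; the spiro centre is destroyed and the cis ring alkene becomes the C3=C4 bond. The step needs carbon rather than oxygen migration and the CH rather than the carbonyl carbon as terminus, which is secured because only carbon migration leaves the cation on the oxygen-bearing carbon and only the CH terminus allows rearomatisation; it also needs the shift to outrun ionisation of the spiro C–O bond, which the anhydrous medium and protonation at the more basic carbonyl oxygen should favour.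

**Compound list**

1 | 5-bromovanillin (3-bromo-4-hydroxy-5-methoxybenzaldehyde) | COc1cc(C=O)cc(Br)c1O | starting material
2 | 3-bromo-5-methoxy-4-(triisopropylsilyloxy)benzaldehyde | COc1cc(C=O)cc(Br)c1O[Si](C(C)C)(C(C)C)C(C)C | intermediate
3 | 3-bromo-5-methoxy-4-(triisopropylsilyloxy)phenyl formate | COc1cc(OC=O)cc(Br)c1O[Si](C(C)C)(C(C)C)C(C)C | intermediate
4 | 3-bromo-5-methoxy-4-(triisopropylsilyloxy)phenol | COc1cc(O)cc(Br)c1O[Si](C(C)C)(C(C)C)C(C)C | intermediate
5 | 1-bromo-3-methoxy-5-(methoxymethoxy)-2-(triisopropylsilyloxy)benzene | COCOc1cc(OC)c(O[Si](C(C)C)(C(C)C)C(C)C)c(Br)c1 | intermediate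
6 | 2-methylbut-3-yn-2-ol | CC(C)(O)C#C | starting material
7 | 4-[3-methoxy-5-(methoxymethoxy)-2-(triisopropylsilyloxy)phenyl]-2-methylbut-3-yn-2-ol | COCOc1cc(OC)c(O[Si](C(C)C)(C(C)C)C(C)C)c(C#CC(C)(C)O)c1 | intermediate
8 | N-methoxy-N-methyl-3-phenylpropanamide | CON(C)C(=O)CCc1ccccc1 | starting material
9 | dilithiated arene (lithium alkoxide of 7, lithiated at the ring carbon between OMe and OMOM) | [Li]c1c(OC)c(O[Si](C(C)C)(C(C)C)C(C)C)c(C#CC(C)(C)O[Li])cc1OCOC | intermediate
10 | 1-[4-(3-hydroxy-3-methylbut-1-yn-1-yl)-2-methoxy-6-(methoxymethoxy)-3-(triisopropylsilyloxy)phenyl]-3-phenylpropan-1-one | COCOc1cc(C#CC(C)(C)O)c(O[Si](C(C)C)(C(C)C)C(C)C)c(OC)c1C(=O)CCc1ccccc1 | intermediate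
11 | 1-{4-[(1Z)-3-hydroxy-3-methylbut-1-en-1-yl]-2-methoxy-6-(methoxymethoxy)-3-(triisopropylsilyloxy)phenyl}-3-phenylpropan-1-one | COCOc1cc(/C=C\C(C)(C)O)c(O[Si](C(C)C)(C(C)C)C(C)C)c(OC)c1C(=O)CCc1ccccc1 | intermediate
12 | 1-{3-hydroxy-4-[(1Z)-3-hydroxy-3-methylbut-1-en-1-yl]-2-methoxy-6-(methoxymethoxy)phenyl}-3-phenylpropan-1-one | COCOc1cc(/C=C\C(C)(C)O)c(O)c(OC)c1C(=O)CCc1ccccc1 | intermediate
13 | (±)-7-methoxy-9-(methoxymethoxy)-2,2-dimethyl-8-(3-phenylpropanoyl)-1-oxaspiro[4.5]deca-3,7,9-trien-6-one (racemic at the spiro carbon) | COCOC1=CC2(C=CC(C)(C)O2)C(=O)C(OC)=C1C(=O)CCc1ccccc1 | intermediate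
14 | 1-[8-hydroxy-7-methoxy-5-(methoxymethoxy)-2,2-dimethyl-2H-chromen-6-yl]-3-phenylpropan-1-one | COCOc1c(C(=O)CCc2ccccc2)c(OC)c(O)c2OC(C)(C)C=Cc12 | intermediate
15 | Flemistrictin D, 1-(5,8-dihydroxy-7-methoxy-2,2-dimethyl-2H-chromen-6-yl)-3-phenylpropan-1-one | COc1c(O)c2c(c(O)c1C(=O)CCc1ccccc1)C=CC(C)(C)O2 | target

**Step count and risks**

Total step count: 9. Longest linear sequence: 9 steps (1 → 15).

Steps most likely to fail:

1. Step 9. The spiro C–O bond may ionise (retro-oxa-Michael, pushed by the enol ether oxygen) faster than the 1,2-shift, so that the ring-opened quinone recloses in the wrong sense, or the electron-rich chromene may oligomerise in acid.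
Fallback (direct ring closure instead of ring enlargement): it sets out from 5 and comes back to the route at 14. Buffered TBAF on 5 should give 2-bromo-6-methoxy-4-(methoxymethoxy)phenol F1. Copper-catalysed hydroxylation of the aryl bromide (CuI, 8-hydroxyquinoline, KOH, DMSO/H2O, 100 °C) should give 3-methoxy-5-(methoxymethoxy)benzene-1,2-diol F2. Condensation of F2 with 3-methylbut-2-enal (ethylenediammonium diacetate, toluene, reflux, under argon) should proceed by C-alkylation at the ring carbon between the hydroxyl and the OMOM group, dehydration and oxa-6π-electrocyclisation to 7-methoxy-5-(methoxymethoxy)-2,2-dimethyl-2H-chromen-8-ol F3. Treatment with n-BuLi (2.2 equiv) should give the dilithiated chromene F4 (phenoxide plus aryllithium between OMe and OMOM), which is acylated with 8 to give 14. The acid methanolysis that closes step 9 then gives 15.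

2. Step 8. Acetate or adventitious water may attack the para carbon that carries the electron-releasing OMOM group (oxidation to the quinone), or the acid released may trigger cyclodehydration of 12, instead of ortho spirocyclisation.
Fallback (exchange of the donor acetal for an electron-poor acetate before the oxidation): it sets out from 10 and comes back at 15. HCl in MeOH at the acid-tolerant alkyne stage should give 1-[6-hydroxy-4-(3-hydroxy-3-methylbut-1-yn-1-yl)-2-methoxy-3-(triisopropylsilyloxy)phenyl]-3-phenylpropan-1-one F5. Ac2O, pyridine and catalytic DMAP at 0 °C should give 5-(3-hydroxy-3-methylbut-1-yn-1-yl)-3-methoxy-2-(3-phenylpropanoyl)-4-(triisopropylsilyloxy)phenyl acetate F6. Lindlar semi-hydrogenation should give 5-[(1Z)-3-hydroxy-3-methylbut-1-en-1-yl]-3-methoxy-2-(3-phenylpropanoyl)-4-(triisopropylsilyloxy)phenyl acetate F7. Buffered TBAF should give 4-hydroxy-5-[(1Z)-3-hydroxy-3-methylbut-1-en-1-yl]-3-methoxy-2-(3-phenylpropanoyl)phenyl acetate F8. PhI(OAc)2 with NaHCO3 should now cyclise at the ortho carbon only, giving (±)-7-methoxy-2,2-dimethyl-6-oxo-8-(3-phenylpropanoyl)-1-oxaspiro[4.5]deca-3,7,9-trien-9-yl acetate F9. CSA in CH2Cl2 should effect the same 1,2-shift to 8-hydroxy-7-methoxy-2,2-dimethyl-6-(3-phenylpropanoyl)-2H-chromen-5-yl acetate F10, the enol acetate being unable to push out the spiro oxygen. K2CO3 in MeOH under argon should then give 15.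

3. Step 5. The hindered 2,6-dialkoxyaryllithium may take a proton from the enolisable amide instead of adding to it, returning 7.
Fallback (carbonyl addition and oxidation instead of acyl substitution): it sets out from 7 and comes back at 10. The dilithiated arene 9 is generated as before and quenched with 3-phenylpropanal to give 1-[4-(3-hydroxy-3-methylbut-1-yn-1-yl)-2-methoxy-6-(methoxymethoxy)-3-(triisopropylsilyloxy)phenyl]-3-phenylpropan-1-ol F11 (racemic). Dess–Martin periodinane should oxidise the secondary benzylic alcohol, and not the tertiary one, to give 10.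

**Further compounds**

F1 | step 9 | 2-bromo-6-methoxy-4-(methoxymethoxy)phenol | COCOc1cc(Br)c(O)c(OC)c1
F2 | step 9 | 3-methoxy-5-(methoxymethoxy)benzene-1,2-diol | COCOc1cc(O)c(O)c(OC)c1
F3 | step 9 | 7-methoxy-5-(methoxymethoxy)-2,2-dimethyl-2H-chromen-8-ol | COCOc1cc(OC)c(O)c2OC(C)(C)C=Cc12
F4 | step 9 | dilithiated chromene (lithium 8-phenoxide of F3, lithiated at C6) | [Li]c1c(OC)c(O[Li])c2OC(C)(C)C=Cc2c1OCOC
F5 | step 8 | 1-[6-hydroxy-4-(3-hydroxy-3-methylbut-1-yn-1-yl)-2-methoxy-3-(triisopropylsilyloxy)phenyl]-3-phenylpropan-1-one | Oc1cc(C#CC(C)(C)O)c(O[Si](C(C)C)(C(C)C)C(C)C)c(OC)c1C(=O)CCc1ccccc1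
F6 | step 8 | 5-(3-hydroxy-3-methylbut-1-yn-1-yl)-3-methoxy-2-(3-phenylpropanoyl)-4-(triisopropylsilyloxy)phenyl acetate | CC(=O)Oc1cc(C#CC(C)(C)O)c(O[Si](C(C)C)(C(C)C)C(C)C)c(OC)c1C(=O)CCc1ccccc1
F7 | step 8 | 5-[(1Z)-3-hydroxy-3-methylbut-1-en-1-yl]-3-methoxy-2-(3-phenylpropanoyl)-4-(triisopropylsilyloxy)phenyl acetate | CC(=O)Oc1cc(/C=C\C(C)(C)O)c(O[Si](C(C)C)(C(C)C)C(C)C)c(OC)c1C(=O)CCc1ccccc1
F8 | step 8 | 4-hydroxy-5-[(1Z)-3-hydroxy-3-methylbut-1-en-1-yl]-3-methoxy-2-(3-phenylpropanoyl)phenyl acetate | CC(=O)Oc1cc(/C=C\C(C)(C)O)c(O)c(OC)c1C(=O)CCc1ccccc1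
F9 | step 8 | (±)-7-methoxy-2,2-dimethyl-6-oxo-8-(3-phenylpropanoyl)-1-oxaspiro[4.5]deca-3,7,9-trien-9-yl acetate | CC(=O)OC1=CC2(C=CC(C)(C)O2)C(=O)C(OC)=C1C(=O)CCc1ccccc1
F10 | step 8 | 8-hydroxy-7-methoxy-2,2-dimethyl-6-(3-phenylpropanoyl)-2H-chromen-5-yl acetate | CC(=O)Oc1c(C(=O)CCc2ccccc2)c(OC)c(O)c2OC(C)(C)C=Cc12
F11 | step 5 | 1-[4-(3-hydroxy-3-methylbut-1-yn-1-yl)-2-methoxy-6-(methoxymethoxy)-3-(triisopropylsilyloxy)phenyl]-3-phenylpropan-1-ol (racemic) | COCOc1cc(C#CC(C)(C)O)c(O[Si](C(C)C)(C(C)C)C(C)C)c(OC)c1C(O)CCc1ccccc1
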